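**Plan**

- Target numbering: cyclobutane C1 (CO2H), C2 and C3 (quaternary, each with CH3 and a pyranone), C4 (CO2CH3); pyranone atoms O1 to C6.
- Retrosynthetic cuts, in order: the ester C–O bond at C4 (back to a meso anhydride); the O1–C6 bond of both pyranones (two ynone tert-butyl esters); both pyranone C4–C5 bonds (diyne plus two molecules of a methylmalonyl chloride); both pyranone C5 carbons (dialdehyde homologation); cyclobutane bonds C1–C2 and C3–C4 (two maleic anhydrides).
- Forward order: the cyclobutane arises first by crossed [2+2] photocycloaddition, the side chains are grown as alkynes, both pyranone rings close together in one gold-catalysed step, then O-methylation and differentiation of the two carboxyl groups.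
- Enabling feature: each pyranone O1–C6 bond ends at C6, the ring atom bonded to quaternary C2 or C3 of the cyclobutane, so C6 can be carried as a slim sp carbon beside two adjacent quaternary centres until the heterocycles are closed.
- Stereochemistry: the relative configuration of all four centres comes from the cis,anti,cis photoadduct; the absolute configuration comes from quinidine-mediated methanolysis of a meso anhydride in the last step.

Key step: step 10

Assumption: cinchona-mediated methanolysis of the late meso anhydride is taken to follow the facial sense known for cis-fused bicyclic succinic anhydrides, with quinidine addressing the carbonyl on the carbon that becomes C4 of the target; quinine would address the other carbonyl.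

**Route**

Step 1
Reactants: 1 maleic anhydride; 2 2,3-dimethylmaleic anhydride
Product: 3 cis,anti,cis-1,2-dimethylcyclobutane-1,2,3,4-tetracarboxylic 1,2:3,4-dianhydride (meso)
Conditions: 1 (5 equiv), benzophenone (20 mol%), MeCN, hν (350 nm, Pyrex), rt; excess 1 sublimed off, 3 crystallised
Reagents that add atoms: none
Why: Benzophenone transfers triplet energy to 2, whose excited state adds to the excess of 1 in a stepwise crossed [2+2] photocycloaddition (the reaction type of maleic anhydride photodimerisation); each five-membered ring enforces a cis pair and the 1,4-biradical should close with the two anhydride rings on opposite faces as in both homodimers, which puts the future carboxyl pair on the face of the two methyl groups and sets all four ring stereocentres in their relative sense.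

Step 2
Reactants: 3 crossed dianhydride
Product: 5 di-tert-butyl 1,5-dimethyl-2,4-dioxo-3-oxabicyclo[3.2.0]heptane-6,7-dicarboxylate (meso), via mono-tert-butyl hemiester 4 (not isolated)
Conditions: t-BuOH (5 equiv), 4-(dimethylamino)pyridine (20 mol%), THF, 50 °C; citric acid wash; then Cl3CC(=NH)Ot-Bu (2 equiv), CH2Cl2–cyclohexane, rt
Reagents that add atoms: tert-butanol, CC(C)(C)O; tert-butyl 2,2,2-trichloroacetimidate, CC(C)(C)OC(=N)C(Cl)(Cl)Cl
Why: Nucleophile-catalysed alcoholysis followed by trichloroacetimidate esterification: the anhydride flanked by two CH carbons is opened by the bulky alcohol while the one flanked by two quaternary carbons is shielded on both faces, and the imidate then alkylates the freed acid without base, so no stereocentre is touched.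

Step 3
Reactants: 5 di-tert-butyl ester anhydride
Product: 6 di-tert-butyl 1,5-dimethyl-2-oxo-3-oxabicyclo[3.2.0]heptane-6,7-dicarboxylate (racemic)
Conditions: NaBH4 (1.5 equiv), THF, 0 °C to rt; then 1 M citric acid, rt
Reagents that add atoms: none
Why: NaBH4 reduction of a cyclic anhydride to a γ-lactone: only the anhydride carbonyl is electrophilic enough for borohydride, the carboxylate formed beside it resists further reduction and the hydroxy acid lactonises on acidification, tert-butyl esters being inert.

Step 4
Reactants: 6 lactone
Product: 7 di-tert-butyl 3,4-bis(hydroxymethyl)-3,4-dimethylcyclobutane-1,2-dicarboxylate (meso; esters cis to each other and to both methyls)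
Conditions: LiBH4 (2 equiv), THF, 0 °C to rt; aq. NH4Cl
Reagents that add atoms: none
Why: LiBH4 reduction of a lactone to a 1,4-diol: lactones are reduced far faster than tert-butyl esters, and the alkoxides formed lie trans to the neighbouring esters on the four-membered ring, so they cannot translactonise.

Step 5
Reactants: 7 diol
Product: 8 di-tert-butyl 3,4-diformyl-3,4-dimethylcyclobutane-1,2-dicarboxylate (meso)
Conditions: (COCl)2, DMSO, CH2Cl2, −78 °C; Et3N, −78 to 0 °C; used directly
Reagents that add atoms: none
Why: Swern oxidation: both hydroxyls become alkoxysulfonium ions at −78 °C before base is added, so the dialdehyde forms without passing through a lactol that would be over-oxidised to the lactone, and the formyl-bearing carbons are quaternary and cannot epimerise.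

Step 6
Reactants: 8 dialdehyde
Product: 9 di-tert-butyl 3,4-diethynyl-3,4-dimethylcyclobutane-1,2-dicarboxylate (meso)
Conditions: dimethyl (1-diazo-2-oxopropyl)phosphonate (3 equiv), K2CO3 (4 equiv), MeOH, 0 °C to rt
Reagents that add atoms: dimethyl (1-diazo-2-oxopropyl)phosphonate, COP(=O)(OC)C(=[N+]=[N-])C(C)=O
Why: Seyferth–Gilbert homologation with the Ohira–Bestmann reagent: methanolysis releases the diazomethylphosphonate anion, which adds to each non-enolisable aldehyde and, after loss of dimethyl phosphate and N2, gives the terminal alkyne by 1,2-shift in the alkylidene carbene, under carbonate conditions mild enough to leave the tert-butyl esters and their α-centres alone.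

Step 7
Reactants: 10 2,2,5-trimethyl-1,3-dioxane-4,6-dione
Product: 11 3-tert-butoxy-2-methyl-3-oxopropanoic acid (racemic)
Conditions: t-BuOH, reflux
Reagents that add atoms: tert-butanol, CC(C)(C)O
Why: Thermal alcoholysis of a Meldrum's acid derivative: tert-butanol opens the dioxanedione and acetone is expelled, which gives the malonic half-ester directly.

Step 8
Reactants: 11 malonic half-ester
Product: 12 tert-butyl 3-chloro-2-methyl-3-oxopropanoate (racemic)
Conditions: (COCl)2, DMF (cat.), CH2Cl2, 0 °C to rt; evaporate, use crude at once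
Reagents that add atoms: oxalyl chloride, O=C(Cl)C(=O)Cl
Why: Acid chloride formation with oxalyl chloride under Vilsmeier catalysis at low temperature, the crude chloride being used immediately because it is prone to lose HCl to the ketene.

Step 9
Reactants: 9 diyne; 12 acid chloride (two equivalents enter the product, one for each alkyne)
Product: 14 di-tert-butyl 3,4-bis(5-tert-butoxy-4-methyl-3,5-dioxopent-1-yn-1-yl)-3,4-dimethylcyclobutane-1,2-dicarboxylate, via bis(tributylstannylalkyne) 13 (not isolated)
Conditions: Bu3SnOMe (2.2 equiv), ZnBr2 (10 mol%), THF, rt; evaporate; then 12 (2.5 equiv), Pd(PPh3)4 (5 mol%), THF, 40 °C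
Reagents that add atoms: tert-butyl 3-chloro-2-methyl-3-oxopropanoate (the second equivalent of 12), CC(C(=O)Cl)C(=O)OC(C)(C)C
Why: ZnBr2-catalysed stannylation of both terminal alkynes followed by a twofold Stille-type acylation (alkynylstannane plus acid chloride to the ynone) at zerovalent palladium, each alkyne taking up one molecule of 12 with loss of Bu3SnCl: no amine is present, so the acidic methine of 12 is not turned into a ketene as it would be under acyl Sonogashira conditions; the two new side-chain methine centres form unselectively and are erased in the next step.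

Step 10
Reactants: 14 bis(ynone tert-butyl ester)
Product: 15 di-tert-butyl 3,4-bis(4-hydroxy-3-methyl-2-oxo-2H-pyran-6-yl)-3,4-dimethylcyclobutane-1,2-dicarboxylate (meso)
Conditions: Ph3PAuCl (10 mol%), AgOTf (10 mol%), MeNO2–AcOH (4:1), rt
Reagents that add atoms: none
Why: Cationic monovalent gold (Ph3PAu+ from Ph3PAuCl and AgOTf) binds each alkyne, the carbonyl oxygen of the side-chain tert-butyl ester adds anti to gold at the alkyne carbon bonded to the quaternary cyclobutane carbon, the tert-butoxy oxocarbenium ion loses 2-methylpropene, and protodeauration by AcOH followed by enolisation gives the 4-hydroxy-2-pyranone, twice over. The closest known reaction is the gold-catalysed cyclisation of tert-butyl 3-oxoalk-4-ynoates to 4-hydroxy-2-pyranones. Each pyranone ring closes in the 6-endo-dig mode and forms its O1–C6 bond. No stereocentre is created: the side-chain methine centres of 14 become sp2, and the four ring centres are spectators under neutral to weakly acidic conditions, so the cis diester cannot epimerise and no enolate is available for retro-Michael opening of the cyclobutane. The step needs 6-endo over 5-exo regioselectivity, which the ynone polarisation secures by making the ring-bound alkyne carbon the electrophilic terminus, and it needs chemoselectivity among four tert-butyl esters, which follows from the ring esters lying trans to both alkynes, where they can neither reach a triple bond nor be activated for loss of 2-methylpropene.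

Step 11
Reactants: 15 bis(4-hydroxypyranone)
Product: 16 di-tert-butyl 3,4-bis(4-methoxy-3-methyl-2-oxo-2H-pyran-6-yl)-3,4-dimethylcyclobutane-1,2-dicarboxylate (meso)
Conditions: Me2SO4 (2.5 equiv), K2CO3 (3 equiv), acetone, 40 °C
Reagents that add atoms: dimethyl sulfate, COS(=O)(=O)OC
Why: Williamson-type O-alkylation of the vinylogous acid with dimethyl sulfate and K2CO3 in acetone, conditions known to favour the 4-methoxy-2-pyranone over the 2-methoxy-4-pyranone and too weakly basic to enolise the ring esters.

Step 12
Reactants: 16 bis(4-methoxypyranone) di-tert-butyl ester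
Product: 18 6,7-bis(4-methoxy-3-methyl-2-oxo-2H-pyran-6-yl)-6,7-dimethyl-3-oxabicyclo[3.2.0]heptane-2,4-dione (meso), via diacid 17 (not isolated)
Conditions: TFA–CH2Cl2 (1:2), rt; evaporate with toluene; then Ac2O, 60 °C; evaporate, use crude
Reagents that add atoms: none
Why: Acidolysis of the tert-butyl esters (E1 loss of 2-methylpropene) followed by cyclodehydration of the cis-1,2-diacid with acetic anhydride; the 4-methoxy-2-pyranones tolerate both, and closure to the cis-fused anhydride locks the cis relation of the two carboxyl carbons.

Step 13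
Reactants: 18 meso anhydride
Product: 19 (1S,2R,3S,4R)-4-(methoxycarbonyl)-2,3-bis(4-methoxy-3-methyl-2-oxo-2H-pyran-6-yl)-2,3-dimethylcyclobutane-1-carboxylic acid
Conditions: quinidine (1.1 equiv), MeOH (3 equiv), toluene–CH2Cl2, −55 °C; dilute HCl wash to recover the alkaloid
Reagents that add atoms: methanol, CO
Why: Cinchona-alkaloid-mediated desymmetrising methanolysis of a meso anhydride: quinidine acts as a chiral general base that directs methanol to one of the two enantiotopic carbonyl groups at low temperature, which fixes the absolute configuration of all four stereocentres at once while their relative configuration stays as set in step 1.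

**Compound list**

1 | maleic anhydride | O=C1OC(=O)C=C1 | starting material
2 | 2,3-dimethylmaleic anhydride | CC1=C(C)C(=O)OC1=O | starting material
3 | cis,anti,cis-1,2-dimethylcyclobutane-1,2,3,4-tetracarboxylic 1,2:3,4-dianhydride (meso) | O=C1OC(=O)[C@@H]2[C@H]1[C@@]1(C)C(=O)OC(=O)[C@@]21C | intermediate
4 | 7-(tert-butoxycarbonyl)-1,5-dimethyl-2,4-dioxo-3-oxabicyclo[3.2.0]heptane-6-carboxylic acid (racemic, one enantiomer drawn) | CC(C)(C)OC(=O)[C@@H]1[C@H](C(=O)O)[C@@]2(C)C(=O)OC(=O)[C@@]12C | intermediate
5 | di-tert-butyl 1,5-dimethyl-2,4-dioxo-3-oxabicyclo[3.2.0]heptane-6,7-dicarboxylate (meso; esters on the face of the methyls) | CC(C)(C)OC(=O)[C@@H]1[C@H](C(=O)OC(C)(C)C)[C@@]2(C)C(=O)OC(=O)[C@@]12C | intermediate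
6 | di-tert-butyl 1,5-dimethyl-2-oxo-3-oxabicyclo[3.2.0]heptane-6,7-dicarboxylate (racemic, one enantiomer drawn) | CC(C)(C)OC(=O)[C@@H]1[C@H](C(=O)OC(C)(C)C)[C@@]2(C)COC(=O)[C@@]12C | intermediate
7 | di-tert-butyl 3,4-bis(hydroxymethyl)-3,4-dimethylcyclobutane-1,2-dicarboxylate (meso) | CC(C)(C)OC(=O)[C@@H]1[C@H](C(=O)OC(C)(C)C)[C@@](C)(CO)[C@@]1(C)CO | intermediate
8 | di-tert-butyl 3,4-diformyl-3,4-dimethylcyclobutane-1,2-dicarboxylate (meso) | CC(C)(C)OC(=O)[C@@H]1[C@H](C(=O)OC(C)(C)C)[C@@](C)(C=O)[C@@]1(C)C=O | intermediate
9 | di-tert-butyl 3,4-diethynyl-3,4-dimethylcyclobutane-1,2-dicarboxylate (meso) | CC(C)(C)OC(=O)[C@@H]1[C@H](C(=O)OC(C)(C)C)[C@@](C)(C#C)[C@@]1(C)C#C | intermediate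
10 | 2,2,5-trimethyl-1,3-dioxane-4,6-dione | CC1C(=O)OC(C)(C)OC1=O | starting material
11 | 3-tert-butoxy-2-methyl-3-oxopropanoic acid (racemic) | CC(C(=O)O)C(=O)OC(C)(C)C | intermediate
12 | tert-butyl 3-chloro-2-methyl-3-oxopropanoate (racemic) | CC(C(=O)Cl)C(=O)OC(C)(C)C | intermediate
13 | di-tert-butyl 3,4-dimethyl-3,4-bis[(tributylstannyl)ethynyl]cyclobutane-1,2-dicarboxylate (meso) | CC(C)(C)OC(=O)[C@@H]1[C@H](C(=O)OC(C)(C)C)[C@@](C)(C#C[Sn](CCCC)(CCCC)CCCC)[C@@]1(C)C#C[Sn](CCCC)(CCCC)CCCC | intermediate
14 | di-tert-butyl 3,4-bis(5-tert-butoxy-4-methyl-3,5-dioxopent-1-yn-1-yl)-3,4-dimethylcyclobutane-1,2-dicarboxylate (side-chain methine centres unassigned) | CC(C)(C)OC(=O)[C@@H]1[C@H](C(=O)OC(C)(C)C)[C@@](C)(C#CC(=O)C(C)C(=O)OC(C)(C)C)[C@@]1(C)C#CC(=O)C(C)C(=O)OC(C)(C)C | intermediate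
15 | di-tert-butyl 3,4-bis(4-hydroxy-3-methyl-2-oxo-2H-pyran-6-yl)-3,4-dimethylcyclobutane-1,2-dicarboxylate (meso) | CC(C)(C)OC(=O)[C@@H]1[C@H](C(=O)OC(C)(C)C)[C@@](C)(c2cc(O)c(C)c(=O)o2)[C@@]1(C)c1cc(O)c(C)c(=O)o1 | intermediate
16 | di-tert-butyl 3,4-bis(4-methoxy-3-methyl-2-oxo-2H-pyran-6-yl)-3,4-dimethylcyclobutane-1,2-dicarboxylate (meso) | CC(C)(C)OC(=O)[C@@H]1[C@H](C(=O)OC(C)(C)C)[C@@](C)(c2cc(OC)c(C)c(=O)o2)[C@@]1(C)c1cc(OC)c(C)c(=O)o1 | intermediate
17 | 3,4-bis(4-methoxy-3-methyl-2-oxo-2H-pyran-6-yl)-3,4-dimethylcyclobutane-1,2-dicarboxylic acid (meso) | OC(=O)[C@@H]1[C@H](C(=O)O)[C@@](C)(c2cc(OC)c(C)c(=O)o2)[C@@]1(C)c1cc(OC)c(C)c(=O)o1 | intermediate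
18 | 6,7-bis(4-methoxy-3-methyl-2-oxo-2H-pyran-6-yl)-6,7-dimethyl-3-oxabicyclo[3.2.0]heptane-2,4-dione (meso) | O=C1OC(=O)[C@@H]2[C@H]1[C@@](C)(c1cc(OC)c(C)c(=O)o1)[C@@]2(C)c1cc(OC)c(C)c(=O)o1 | intermediate
19 | (1S,2R,3S,4R)-4-(methoxycarbonyl)-2,3-bis(4-methoxy-3-methyl-2-oxo-2H-pyran-6-yl)-2,3-dimethylcyclobutane-1-carboxylic acid | COC(=O)[C@@H]1[C@H](C(=O)O)[C@@](C)(c2cc(OC)c(C)c(=O)o2)[C@@]1(C)c1cc(OC)c(C)c(=O)o1 | target

**Step count**

Total step count: 13. Longest linear sequence: 11 steps (steps 1 to 6 and 9 to 13); the acid chloride branch (steps 7 and 8) adds 2.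

**Steps most likely to fail**

Step 1. Homodimerisation of either anhydride may compete with the crossed addition, and the biradical may partly close to the syn-fused isomer, so that little of the crossed anti adduct is obtained. The fallback sets out from 2 and returns to the route at 7. LiAlH4 reduction of 2 would give (Z)-2,3-dimethylbut-2-ene-1,4-diol F1, and 2,2-dimethoxypropane with TsOH would convert it into 2,2,5,6-tetramethyl-4,7-dihydro-1,3-dioxepine F2. This electron-rich alkene cannot dimerise under sensitisation and should take up triplet 1 (acetophenone, MeCN, hν) to give the cis,anti,cis anhydride–acetonide photoadduct F3. As in step 2, t-BuOH with 4-(dimethylamino)pyridine would open the anhydride to the mono-tert-butyl hemiester acetonide F4, and tert-butyl trichloroacetimidate would give the di-tert-butyl ester acetonide F5. Aqueous AcOH would then remove the acetonide and deliver diol 7, with no hydride step in the presence of the esters.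

Step 9. The acid chloride may be lost through ketene formation or tert-butyl cleavage before transmetalation, and the coupling may stall after the first of the two acylations. The fallback sets out from 9 and returns at 14, with the polarity of the bond formation reversed. Carboxylation of both alkynes (CO2, silver iodide cat., Cs2CO3, DMF, 50 °C) would give di-tert-butyl 3,4-bis(2-carboxyethynyl)-3,4-dimethylcyclobutane-1,2-dicarboxylate F6. 1,1'-Carbonyldiimidazole would activate it as the bis(acyl imidazolide) F7. Masamune–Brooks C-acylation with magnesium bis(3-tert-butoxy-2-methyl-3-oxopropanoate) F8, made from 11 and Mg(OEt)2, would then give 14 after decarboxylation.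

Step 13. Quinidine may discriminate poorly between the two enantiotopic carbonyl groups, or may address them in the unexpected sense. The fallback sets out from 18 and returns at 19, using the pseudoenantiomeric alkaloid and an ester switch. Quinine-mediated opening of 18 with benzyl alcohol (toluene, −55 °C) should place the benzyl ester on the carbon that must end as the acid, giving the benzyl hemiester F9. Trimethylsilyldiazomethane in toluene–MeOH would methylate the free acid to the benzyl methyl diester F10. Hydrogenolysis (H2, Pd/C, EtOAc, rt, short contact) would remove the benzyl group and give 19. Either alkaloid can serve either sequence, so the required enantiomer stays accessible whichever carbonyl each alkaloid prefers.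

**Further compounds**

F1 | step 1 | (Z)-2,3-dimethylbut-2-ene-1,4-diol | C/C(CO)=C(\C)CO
F2 | step 1 | 2,2,5,6-tetramethyl-4,7-dihydro-1,3-dioxepine | CC1=C(C)COC(C)(C)OC1
F3 | step 1 | cis,anti,cis photoadduct of 1 and F2 (cyclobutane fused to the anhydride and to the dioxepane acetonide, meso) | O=C1OC(=O)[C@@H]2[C@H]1[C@@]1(C)COC(C)(C)OC[C@@]21C
F4 | step 1 | mono-tert-butyl hemiester of the acetonide-protected cyclobutane diacid (racemic, one enantiomer drawn) | CC(C)(C)OC(=O)[C@@H]1[C@H](C(=O)O)[C@@]2(C)COC(C)(C)OC[C@@]12C
F5 | step 1 | di-tert-butyl ester of the acetonide-protected cyclobutane diacid (meso) | CC(C)(C)OC(=O)[C@@H]1[C@H](C(=O)OC(C)(C)C)[C@@]2(C)COC(C)(C)OC[C@@]12C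
F6 | step 9 | di-tert-butyl 3,4-bis(2-carboxyethynyl)-3,4-dimethylcyclobutane-1,2-dicarboxylate (meso) | CC(C)(C)OC(=O)[C@@H]1[C@H](C(=O)OC(C)(C)C)[C@@](C)(C#CC(=O)O)[C@@]1(C)C#CC(=O)O
F7 | step 9 | bis(acyl imidazolide) of F6 | CC(C)(C)OC(=O)[C@@H]1[C@H](C(=O)OC(C)(C)C)[C@@](C)(C#CC(=O)n2ccnc2)[C@@]1(C)C#CC(=O)n1ccnc1
F8 | step 9 | magnesium bis(3-tert-butoxy-2-methyl-3-oxopropanoate) | CC(C(=O)[O-])C(=O)OC(C)(C)C.CC(C(=O)[O-])C(=O)OC(C)(C)C.[Mg+2]
F9 | step 13 | benzyl hemiester from 18 (free acid on the carbon that will carry the methyl ester) | OC(=O)[C@@H]1[C@H](C(=O)OCc2ccccc2)[C@@](C)(c2cc(OC)c(C)c(=O)o2)[C@@]1(C)c1cc(OC)c(C)c(=O)o1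
F10 | step 13 | benzyl methyl diester | COC(=O)[C@@H]1[C@H](C(=O)OCc2ccccc2)[C@@](C)(c2cc(OC)c(C)c(=O)o2)[C@@]1(C)c1cc(OC)c(C)c(=O)o1
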